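**Plan**

- The arene (C1 carries the side chain, C3 the OH, C5 the OMe) is treated as a decarboxylated tetraketide. An ester is restored on C2, which sets the hydrogen-bonded C3–OH apart from the C5–OH that is to be methylated. The C1–C2 ring bond is then cut by retro-aldol to an open 3,5,7-triketo ester.
- The triketo ester is traced to allyl alcohol and an acylketene released from a diketo-dioxinone. The diketo-dioxinone is cut at a ketone–methylene bond into a β-silyloxy Weinreb amide and the dianion of a keto-dioxinone.
- The C14 acyl unit is cut between C2 and C3 (malonate two-carbon unit) and back to a six-carbon ring enamine plus hexanoyl chloride.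
- Forward: the chain is built first, then joined to the dioxinone. The only ring, the benzene ring, is closed by ketene capture and aldol aromatisation. Methylation, removal of the carboxyl group, deprotection and acetylation finish the route.
- The single stereocentre (R) comes from hydrogenation of the β-keto ester with RuCl2[(R)-BINAP] and is carried through unchanged as a silyl ether.

Key step: step 10

Remark: the morpholine enamine of cyclohexanone is taken as a purchased starting material, and salts that are merely protonated on work-up (carboxylates, phenoxides, product enolates) are treated as their neutral forms.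

**Route**

Step 1
Reactants: 1 4-(cyclohex-1-en-1-yl)morpholine; 2 hexanoyl chloride
Product: 4 2-hexanoylcyclohexan-1-one, via acylated enamine 3 (not isolated)
Conditions: Et3N, CH2Cl2, 0 °C → rt; then 6 M aq. HCl, rt → 60 °C
Reagents that add atoms: water (O)
Why: Stork enamine acylation, in which the nucleophilic β-carbon of the enamine attacks the acid chloride, Et3N takes up HCl to leave the vinylogous amide, and aqueous acid hydrolyses it to the 1,3-diketone.

Step 2
Reactants: 4 2-hexanoylcyclohexan-1-one
Product: 5 7-oxododecanoic acid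
Conditions: aq. NaOH, reflux; then conc. HCl to pH 1
Reagents that add atoms: sodium hydroxide ([Na+].[OH-])
Why: Retro-Claisen cleavage of a 2-acylcyclohexanone, in which hydroxide adds to the ring carbonyl and the ring bond to the acyl-bearing carbon breaks to release a stabilised ketone enolate, so the six ring carbons become the carboxyl end of the chain.

Step 3
Reactants: 5 7-oxododecanoic acid; 6 potassium monomethyl malonate
Product: 9 methyl 3,9-dioxotetradecanoate, via acyl imidazolide 7 (not isolated), via acylmalonic half ester 8 (not isolated)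
Conditions: CDI, THF, rt; then MeO2CCH2CO2K, MgCl2, Et3N, THF, rt → 45 °C; 1 M HCl work-up
Reagents that add atoms: none
Why: Masamune–Brooks homologation, in which the acyl imidazolide C-acylates the magnesium enolate of the malonate half ester and the acylmalonate loses CO2, while the isolated C7 ketone is a spectator under these almost neutral conditions.

Step 4
Reactants: 9 methyl 3,9-dioxotetradecanoate
Product: 10 methyl (3R)-3-hydroxy-9-oxotetradecanoate
Conditions: H2 (50 atm), RuCl2[(R)-BINAP] (0.5 mol %), MeOH, 50 °C; aqueous work-up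
Reagents that add atoms: none
Why: Noyori asymmetric hydrogenation, in which the β-keto ester chelates divalent ruthenium through both carbonyl oxygens and hydride is delivered to the face fixed by (R)-BINAP (the sense that gives (R)-3-hydroxy esters from unbranched 3-oxoalkanoates), whereas the non-chelating C9 ketone is not reduced by a diphosphine ruthenium dihalide.

Step 5
Reactants: 10 methyl (3R)-3-hydroxy-9-oxotetradecanoate
Product: 11 methyl (3R)-3-(tert-butyldimethylsilyloxy)-9-oxotetradecanoate
Conditions: TBSCl, imidazole, DMF, rt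
Reagents that add atoms: tert-butyldimethylsilyl chloride (CC(C)(C)[Si](C)(C)Cl)
Why: Standard imidazole-promoted silylation of a secondary alcohol, giving an ether that cannot undergo retro-aldol cleavage and is a poor leaving group in the later enolate steps.

Step 6
Reactants: 11 methyl (3R)-3-(tert-butyldimethylsilyloxy)-9-oxotetradecanoate
Product: 12 methyl (3R)-3-(tert-butyldimethylsilyloxy)-9,9-(ethylenedioxy)tetradecanoate
Conditions: TMSOCH2CH2OTMS, TMSOTf (5 mol %), CH2Cl2, −78 → −20 °C; pyridine quench
Reagents that add atoms: 1,2-bis(trimethylsilyloxy)ethane (C[Si](C)(C)OCCO[Si](C)(C)C)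
Why: Silyl-transfer ketalisation under TMSOTf catalysis converts the dialkyl ketone into its dioxolane under aprotic, low-temperature conditions that leave the secondary silyl ether and the methyl ester untouched.

Step 7
Reactants: 12 methyl (3R)-3-(tert-butyldimethylsilyloxy)-9,9-(ethylenedioxy)tetradecanoate
Product: 13 (3R)-3-(tert-butyldimethylsilyloxy)-9,9-(ethylenedioxy)-N-methoxy-N-methyltetradecanamide
Conditions: MeNH(OMe)·HCl, i-PrMgCl, THF, −20 → 0 °C
Reagents that add atoms: N,O-dimethylhydroxylamine hydrochloride (CNOC.Cl)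
Why: Direct aminolysis of the ester by the chloromagnesium amide formed in the flask gives the Weinreb amide, the amide anion adding to the ester carbonyl faster than it can deprotonate C2, so the β-silyloxy group and the ketal are retained.

Step 8
Reactants: 14 2,2,6-trimethyl-4H-1,3-dioxin-4-one; 15 acetyl chloride
Product: 17 2,2-dimethyl-6-(2-oxopropyl)-4H-1,3-dioxin-4-one, via lithium dienolate 16 (not isolated)
Conditions: LiN(SiMe3)2 (2 equiv per AcCl), THF, −78 °C; then AcCl, −78 °C; aq. NH4Cl
Reagents that add atoms: none
Why: Vinylogous C-acylation of the dioxinone dienolate at its terminal (γ) carbon is the established entry to 6-(2-oxoalkyl)dioxinones, and the second equivalent of dienolate absorbs the proton of the more acidic product.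

Step 9
Reactants: 17 2,2-dimethyl-6-(2-oxopropyl)-4H-1,3-dioxin-4-one; 13 (3R)-3-(tert-butyldimethylsilyloxy)-9,9-(ethylenedioxy)-N-methoxy-N-methyltetradecanamide
Product: 19 6-[(6R)-6-(tert-butyldimethylsilyloxy)-12,12-(ethylenedioxy)-2,4-dioxoheptadecyl]-2,2-dimethyl-4H-1,3-dioxin-4-one, via dilithium dianion 18 (not isolated)
Conditions: LiN(i-Pr)2 (2 equiv per 17), THF, −78 °C; then 13, −78 → −40 °C; aq. NH4Cl; used without chromatography
Reagents that add atoms: none
Why: Claisen-type acylation of a 1,3-dicarbonyl dianion, in which the terminal, last-formed carbanion attacks the Weinreb amide and the chelated tetrahedral adduct shields the new ketone from further attack until work-up.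

Step 10
Reactants: 19 6-[(6R)-6-(tert-butyldimethylsilyloxy)-12,12-(ethylenedioxy)-2,4-dioxoheptadecyl]-2,2-dimethyl-4H-1,3-dioxin-4-one; 20 allyl alcohol
Product: 24 allyl 2,4-dihydroxy-6-[(2R)-2-(tert-butyldimethylsilyloxy)-8,8-(ethylenedioxy)tridecyl]benzoate, via acylketene 21 (not isolated), via triketo ester 22 (not isolated), via aldol adduct 23 (not isolated)
Conditions: allyl alcohol (5 equiv), PhMe, 110 °C; then Cs2CO3, i-PrOH/CH2Cl2, rt; then AcOH
Reagents that add atoms: none
Why: Heating the dioxinone to 110 °C triggers a retro-hetero-Diels–Alder loss of acetone, and the acylketene 21 so formed is captured at its central carbon by allyl alcohol to give the 3,5,7-triketo ester 22. Cs2CO3 then deprotonates C2, the only methylene flanked by the ester and a ketone, and this enolate adds to the C7 ketone in an intramolecular aldol reaction that forms the C2–C7 bond and closes the six-membered carbocycle by a 6-(enolendo)-exo-trig closure to give 23. Loss of water from the tertiary carbinol and enolisation of the C3 and C5 carbonyl groups, driven by aromaticity, deliver the benzene ring of 24. The closest known reaction type is the biomimetic synthesis of β-resorcylate esters from diketo-dioxinones by ketene trapping and aldol aromatisation. No lasting stereocentre is created (the carbinol carbon of 23 becomes an arene carbon), and the existing C9 stereocentre sits outside the reacting array as a silyl ether, which is a poor leaving group and cannot form a hemiketal, so it is not disturbed. The step needs chemoselective intermolecular ketene capture and regioselective ring closure: excess allyl alcohol outruns capture of the ketene by an enol oxygen (pyranone formation), the higher acidity of the doubly activated C2–H favours the C2-to-C7 aldol over attack of C8 on the C3 ketone, and the mild carbonate base avoids the Claisen closure of C6 onto the ester that stronger bases promote.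

Step 11
Reactants: 24 allyl 2,4-dihydroxy-6-[(2R)-2-(tert-butyldimethylsilyloxy)-8,8-(ethylenedioxy)tridecyl]benzoate
Product: 25 allyl 2-hydroxy-4-methoxy-6-[(2R)-2-(tert-butyldimethylsilyloxy)-8,8-(ethylenedioxy)tridecyl]benzoate
Conditions: MeI (1.1 equiv), K2CO3, acetone, rt
Reagents that add atoms: iodomethane (CI)
Why: Williamson O-methylation, in which the C4 hydroxyl (para to the ester, not hydrogen bonded) is the more acidic and more nucleophilic phenol while the C2 hydroxyl is held in a hydrogen bond to the ester carbonyl, so one equivalent of MeI should alkylate C4–OH only.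

Step 12
Reactants: 25 allyl 2-hydroxy-4-methoxy-6-[(2R)-2-(tert-butyldimethylsilyloxy)-8,8-(ethylenedioxy)tridecyl]benzoate
Product: 26 2-hydroxy-4-methoxy-6-[(2R)-2-(tert-butyldimethylsilyloxy)-8,8-(ethylenedioxy)tridecyl]benzoic acid
Conditions: Pd(PPh3)4 (5 mol %), morpholine, THF, rt; pH 4 buffer work-up
Reagents that add atoms: none
Why: Tsuji–Trost deallylation, in which zerovalent palladium ionises the allyl ester to a π-allyl complex that morpholine intercepts, freeing the acid under neutral conditions that keep the silyl ether and the ketal.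

Step 13
Reactants: 26 2-hydroxy-4-methoxy-6-[(2R)-2-(tert-butyldimethylsilyloxy)-8,8-(ethylenedioxy)tridecyl]benzoic acid
Product: 27 3-[(2R)-2-(tert-butyldimethylsilyloxy)-8,8-(ethylenedioxy)tridecyl]-5-methoxyphenol
Conditions: dry DMF, 130 °C
Reagents that add atoms: none
Why: Thermal protodecarboxylation, in which the ortho hydroxyl and para methoxy groups make the ipso carbon basic enough to take up the carboxyl proton and the resulting cyclohexadienone expels CO2, as 2-hydroxy-4-alkoxy-6-alkylbenzoic acids do on heating, and the step is placed before desilylation so that a free side-chain alcohol cannot lactonise onto the carboxyl group.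

Step 14
Reactants: 27 3-[(2R)-2-(tert-butyldimethylsilyloxy)-8,8-(ethylenedioxy)tridecyl]-5-methoxyphenol
Product: 28 (12R)-12-hydroxy-13-(3-hydroxy-5-methoxyphenyl)tridecan-6-one
Conditions: 2 M aq. HCl, THF, rt → 40 °C
Reagents that add atoms: water (O)
Why: Aqueous acid hydrolyses the dioxolane and the secondary silyl ether in one operation, and the homobenzylic carbinol does not ionise under these conditions, so its configuration is kept.

Step 15
Reactants: 28 (12R)-12-hydroxy-13-(3-hydroxy-5-methoxyphenyl)tridecan-6-one
Product: 29 (2R)-1-(3-acetoxy-5-methoxyphenyl)-8-oxotridecan-2-yl acetate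
Conditions: Ac2O, pyridine, DMAP (cat.), CH2Cl2, rt
Reagents that add atoms: acetic anhydride (CC(=O)OC(C)=O)
Why: DMAP-catalysed O-acylation esterifies both the secondary alcohol and the phenol without touching the C–O bond of the stereocentre.

Step 16
Reactants: 29 (2R)-1-(3-acetoxy-5-methoxyphenyl)-8-oxotridecan-2-yl acetate
Product: 30 (2R)-1-(3-hydroxy-5-methoxyphenyl)-8-oxotridecan-2-yl acetate (CNP0302149.1)
Conditions: NH4OAc, MeOH–H2O (4:1), rt
Reagents that add atoms: none
Why: Chemoselective solvolysis, since an aryl acetate is a far better acyl donor than an alkyl acetate (phenoxide leaving group), so neutral ammonium acetate in aqueous methanol should cleave only the phenolic ester.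

**Compound list**

1 | 4-(cyclohex-1-en-1-yl)morpholine | C1CCC(=CC1)N1CCOCC1 | starting material
2 | hexanoyl chloride | CCCCCC(Cl)=O | starting material
3 | 1-[2-(morpholin-4-yl)cyclohex-1-en-1-yl]hexan-1-one | CCCCCC(=O)C1=C(CCCC1)N1CCOCC1 | intermediate
4 | 2-hexanoylcyclohexan-1-one (racemic, enolisable) | CCCCCC(=O)C1CCCCC1=O | intermediate
5 | 7-oxododecanoic acid | CCCCCC(=O)CCCCCC(O)=O | intermediate
6 | potassium monomethyl malonate | COC(=O)CC(=O)[O-].[K+] | starting material
7 | 1-(1H-imidazol-1-yl)dodecane-1,7-dione | CCCCCC(=O)CCCCCC(=O)n1ccnc1 | intermediate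
8 | 2-(methoxycarbonyl)-3,9-dioxotetradecanoic acid (formed as its magnesium salt) | CCCCCC(=O)CCCCCC(=O)C(C(=O)OC)C(O)=O | intermediate
9 | methyl 3,9-dioxotetradecanoate | CCCCCC(=O)CCCCCC(=O)CC(=O)OC | intermediate
10 | methyl (3R)-3-hydroxy-9-oxotetradecanoate | CCCCCC(=O)CCCCC[C@H](CC(=O)OC)O | intermediate
11 | methyl (3R)-3-(tert-butyldimethylsilyloxy)-9-oxotetradecanoate | CCCCCC(=O)CCCCC[C@H](CC(=O)OC)O[Si](C)(C)C(C)(C)C | intermediate
12 | methyl (3R)-3-(tert-butyldimethylsilyloxy)-9,9-(ethylenedioxy)tetradecanoate | CCCCCC1(OCCO1)CCCCC[C@H](CC(=O)OC)O[Si](C)(C)C(C)(C)C | intermediate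
13 | (3R)-3-(tert-butyldimethylsilyloxy)-9,9-(ethylenedioxy)-N-methoxy-N-methyltetradecanamide | CCCCCC1(OCCO1)CCCCC[C@H](CC(=O)N(C)OC)O[Si](C)(C)C(C)(C)C | intermediate
14 | 2,2,6-trimethyl-4H-1,3-dioxin-4-one | CC1=CC(=O)OC(C)(C)O1 | starting material
15 | acetyl chloride | CC(Cl)=O | starting material
16 | lithium 2,2-dimethyl-6-methylidene-6H-1,3-dioxin-4-olate | [Li+].[O-]C1=CC(=C)OC(C)(C)O1 | intermediate
17 | 2,2-dimethyl-6-(2-oxopropyl)-4H-1,3-dioxin-4-one | CC(=O)CC1=CC(=O)OC(C)(C)O1 | intermediate
18 | dilithium dianion of 17 (dienolate of the ring plus terminal enolate of the side chain) | [Li+].[Li+].C=C([O-])C=C1C=C([O-])OC(C)(C)O1 | intermediate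
19 | 6-[(6R)-6-(tert-butyldimethylsilyloxy)-12,12-(ethylenedioxy)-2,4-dioxoheptadecyl]-2,2-dimethyl-4H-1,3-dioxin-4-one | CCCCCC1(OCCO1)CCCCC[C@H](CC(=O)CC(=O)CC2=CC(=O)OC(C)(C)O2)O[Si](C)(C)C(C)(C)C | intermediate
20 | allyl alcohol | C=CCO | starting material
21 | acylketene: (9R)-9-(tert-butyldimethylsilyloxy)-15,15-(ethylenedioxy)-3,5,7-trioxoicos-1-en-1-one | CCCCCC1(OCCO1)CCCCC[C@H](CC(=O)CC(=O)CC(=O)C=C=O)O[Si](C)(C)C(C)(C)C | intermediate
22 | allyl (9R)-9-(tert-butyldimethylsilyloxy)-15,15-(ethylenedioxy)-3,5,7-trioxoicosanoate | CCCCCC1(OCCO1)CCCCC[C@H](CC(=O)CC(=O)CC(=O)CC(=O)OCC=C)O[Si](C)(C)C(C)(C)C | intermediate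
23 | allyl 2-hydroxy-2-[(2R)-2-(tert-butyldimethylsilyloxy)-8,8-(ethylenedioxy)tridecyl]-4,6-dioxocyclohexane-1-carboxylate (ring stereocentres undefined) | CCCCCC1(OCCO1)CCCCC[C@H](CC2(O)CC(=O)CC(=O)C2C(=O)OCC=C)O[Si](C)(C)C(C)(C)C | intermediate
24 | allyl 2,4-dihydroxy-6-[(2R)-2-(tert-butyldimethylsilyloxy)-8,8-(ethylenedioxy)tridecyl]benzoate | CCCCCC1(OCCO1)CCCCC[C@H](Cc2cc(O)cc(O)c2C(=O)OCC=C)O[Si](C)(C)C(C)(C)C | intermediate
25 | allyl 2-hydroxy-4-methoxy-6-[(2R)-2-(tert-butyldimethylsilyloxy)-8,8-(ethylenedioxy)tridecyl]benzoate | CCCCCC1(OCCO1)CCCCC[C@H](Cc2cc(OC)cc(O)c2C(=O)OCC=C)O[Si](C)(C)C(C)(C)C | intermediate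
26 | 2-hydroxy-4-methoxy-6-[(2R)-2-(tert-butyldimethylsilyloxy)-8,8-(ethylenedioxy)tridecyl]benzoic acid | CCCCCC1(OCCO1)CCCCC[C@H](Cc2cc(OC)cc(O)c2C(O)=O)O[Si](C)(C)C(C)(C)C | intermediate
27 | 3-[(2R)-2-(tert-butyldimethylsilyloxy)-8,8-(ethylenedioxy)tridecyl]-5-methoxyphenol | CCCCCC1(OCCO1)CCCCC[C@H](Cc2cc(OC)cc(O)c2)O[Si](C)(C)C(C)(C)C | intermediate
28 | (12R)-12-hydroxy-13-(3-hydroxy-5-methoxyphenyl)tridecan-6-one | CCCCCC(=O)CCCCC[C@H](Cc1cc(O)cc(OC)c1)O | intermediate
29 | (2R)-1-(3-acetoxy-5-methoxyphenyl)-8-oxotridecan-2-yl acetate | CCCCCC(=O)CCCCC[C@H](Cc1cc(OC(C)=O)cc(OC)c1)OC(C)=O | intermediate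
30 | (2R)-1-(3-hydroxy-5-methoxyphenyl)-8-oxotridecan-2-yl acetate | CCCCCC(=O)CCCCC[C@H](Cc1cc(O)cc(OC)c1)OC(C)=O | target

**Count**

Total steps: 16. Longest linear sequence: 15 (steps 1–7 and 9–16, from 1 to 30); step 8 is a one-step branch.

**Steps most likely to fail**

Step 10. The acylketene may be captured intramolecularly by an enol oxygen before allyl alcohol reaches it. The open triketo ester may also close in the Claisen sense, or lose the silyloxy group by β-elimination, before the aldol closure. The fallback forms the same C–C bond and the same ring without the thermolysis. It sets out from 19: Et3N in CH2Cl2 at rt lets the dioxinone C5 (the masked ester α-carbon) add to the distal ketone, and dehydration should give 5-[(2R)-2-(tert-butyldimethylsilyloxy)-8,8-(ethylenedioxy)tridecyl]-7-hydroxy-2,2-dimethyl-4H-1,3-benzodioxin-4-one F1. In F1 the ortho oxygen is tied up in the acetonide, so MeI and K2CO3 in acetone can only methylate the remaining phenol, giving 5-[(2R)-2-(tert-butyldimethylsilyloxy)-8,8-(ethylenedioxy)tridecyl]-7-methoxy-2,2-dimethyl-4H-1,3-benzodioxin-4-one F2. Aqueous KOH in THF/MeOH at 50 °C, then acidification to pH 4, opens the dioxinone ring and returns to the route at 26.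

Step 9. Proton transfer from C2 of the amide to the dianion, slow acylation, or expulsion of the β-silyloxy group could stall the chain-joining. The fallback replaces the Claisen-type acylation by aldol addition and oxidation. It sets out from 12: i-Bu2AlH in CH2Cl2 at −78 °C should give (3R)-3-(tert-butyldimethylsilyloxy)-9,9-(ethylenedioxy)tetradecanal F3. The dianion 18 (from 17 and LiN(i-Pr)2, THF, −78 °C) adds to this aldehyde through its terminal carbon to give 6-[(6R)-6-(tert-butyldimethylsilyloxy)-12,12-(ethylenedioxy)-4-hydroxy-2-oxoheptadecyl]-2,2-dimethyl-4H-1,3-dioxin-4-one F4, as a mixture of epimers at the new carbinol, which does not matter. Dess–Martin periodinane in CH2Cl2 oxidises that carbinol and returns to the route at 19.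

Step 13. At 130 °C the neighbouring carboxylic acid may take over or cleave the silyl group, and lactonisation of the freed alcohol could then outrun loss of CO2. Decarboxylation may also stop short of completion. The fallback uses the lactone deliberately and removes CO2 under basic conditions, where a carboxylate cannot lactonise. It sets out from 25: Bu4NF in THF frees the alkoxide, which closes onto the allyl ester to give (3R)-3-[6,6-(ethylenedioxy)undecyl]-8-hydroxy-6-methoxy-3,4-dihydroisocoumarin F5. Aqueous KOH in MeOH at 120 °C (sealed vessel) opens the lactone by acyl–oxygen cleavage and decarboxylates the 2-oxidobenzoate, the known saponification–decarboxylation of 2,4-dioxygenated benzoates, to give 3-[(2R)-8,8-(ethylenedioxy)-2-hydroxytridecyl]-5-methoxyphenol F6. Hydrolysis of the dioxolane with 2 M aq. HCl in THF returns to the route at 28.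

**Further compounds**

F1 | step 10 | 5-[(2R)-2-(tert-butyldimethylsilyloxy)-8,8-(ethylenedioxy)tridecyl]-7-hydroxy-2,2-dimethyl-4H-1,3-benzodioxin-4-one | CCCCCC1(OCCO1)CCCCC[C@H](Cc2cc(O)cc3OC(C)(C)OC(=O)c23)O[Si](C)(C)C(C)(C)C
F2 | step 10 | 5-[(2R)-2-(tert-butyldimethylsilyloxy)-8,8-(ethylenedioxy)tridecyl]-7-methoxy-2,2-dimethyl-4H-1,3-benzodioxin-4-one | CCCCCC1(OCCO1)CCCCC[C@H](Cc2cc(OC)cc3OC(C)(C)OC(=O)c23)O[Si](C)(C)C(C)(C)C
F3 | step 9 | (3R)-3-(tert-butyldimethylsilyloxy)-9,9-(ethylenedioxy)tetradecanal | CCCCCC1(OCCO1)CCCCC[C@H](CC=O)O[Si](C)(C)C(C)(C)C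
F4 | step 9 | 6-[(6R)-6-(tert-butyldimethylsilyloxy)-12,12-(ethylenedioxy)-4-hydroxy-2-oxoheptadecyl]-2,2-dimethyl-4H-1,3-dioxin-4-one | CCCCCC1(OCCO1)CCCCC[C@H](CC(O)CC(=O)CC2=CC(=O)OC(C)(C)O2)O[Si](C)(C)C(C)(C)C
F5 | step 13 | (3R)-3-[6,6-(ethylenedioxy)undecyl]-8-hydroxy-6-methoxy-3,4-dihydroisocoumarin | CCCCCC1(OCCO1)CCCCC[C@H](Cc2cc(OC)cc(O)c2C3=O)O3
F6 | step 13 | 3-[(2R)-8,8-(ethylenedioxy)-2-hydroxytridecyl]-5-methoxyphenol | CCCCCC1(OCCO1)CCCCC[C@H](Cc2cc(O)cc(OC)c2)O
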